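**Retrosynthetic overview**
- Structural feature: ring B (C1'–C6') is a resorcinol. O2' and O4' flank C3', which carries C4'' of the dimethylpyran (ring D). Only O2' belongs to ring D, so the two oxygens must be told apart.
- Key disconnection: ring B is cut into the vinylketene derived from diazo ketone 19 by photo-Wolff rearrangement and the prenyl siloxyalkyne 23. The bonds formed are C1'–C6', C1'–C2', C3'–C4' and C4'–C5', and ring B is born with O4'–H and O2'–TIPS.
- Diazo ketone 19 goes back through vinyl ketone 17 and Weinreb amide 15 to the (R)-β-benzylbutyrolactone 13, and from there to a Stobbe half-ester whose asymmetric hydrogenation sets C3. The C6 prenyl group comes from a Claisen–Cope shift of the O-prenyl ether that masks O1.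
- Order of rings: A (bought), C (Mitsunobu, step 9), B (step 14), D (aerobic Pd cyclisation, step 17).

Key step: step 14

Remark on the chemistry: the target SMILES is read as (3R). Isoflavan numbering is used (ring B primed, pyran ring D doubly primed).

**Step 1**
Reactants: 1 2,4,6-trihydroxybenzaldehyde
Product: 2 2,6-dihydroxy-4-(methoxymethoxy)benzaldehyde
Conditions: MOMCl (1.0 equiv), i-Pr2NEt (1.1 equiv), THF, 0 °C
Reagents that add atoms: chloromethyl methyl ether (MOMCl), COCCl
Why: Williamson-type O-alkylation in which the 4-OH, the most acidic hydroxyl and the only one not held in a hydrogen bond to the aldehyde, should take the single equivalent of MOMCl.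

**Step 2**
Reactants: 2 2,6-dihydroxy-4-(methoxymethoxy)benzaldehyde
Product: 3 2-hydroxy-6-methoxy-4-(methoxymethoxy)benzaldehyde
Conditions: MeI (1.05 equiv), K2CO3 (1.1 equiv), acetone, rt to 40 °C
Reagents that add atoms: iodomethane, CI
Why: Williamson ether synthesis on one of two equivalent hydroxyls, which should stop at the monoether because the remaining OH is then locked in a strong hydrogen bond to the carbonyl group.

**Step 3**
Reactants: 3 2-hydroxy-6-methoxy-4-(methoxymethoxy)benzaldehyde; 4 prenyl bromide
Product: 5 2-methoxy-4-(methoxymethoxy)-6-[(3-methylbut-2-en-1-yl)oxy]benzaldehyde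
Conditions: K2CO3, DMF, rt to 40 °C
Reagents that add atoms: none
Why: Williamson ether synthesis (SN2 at the primary allylic carbon) that gives a prenyl ether serving both as the mask of the future O1 and as the source of the C6 prenyl group.

**Step 4**
Reactants: 5 2-methoxy-4-(methoxymethoxy)-6-[(3-methylbut-2-en-1-yl)oxy]benzaldehyde; 6 dimethyl succinate
Product: 7 (E)-3-(methoxycarbonyl)-4-{2-methoxy-4-(methoxymethoxy)-6-[(3-methylbut-2-en-1-yl)oxy]phenyl}but-3-enoic acid
Conditions: NaOMe (1.5 equiv), MeOH, reflux; cold 1 M HCl to pH 3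
Reagents that add atoms: none
Why: Stobbe condensation, driven by irreversible E1cB opening of the paraconic ester, joins the succinate unit to the aldehyde directly and so avoids a 2,4,6-trioxygenated benzyl halide, which would ionise too easily to be handled.

**Step 5**
Reactants: 7 (E)-half-ester
Product: 8 (3R)-3-(methoxycarbonyl)-4-{2-methoxy-4-(methoxymethoxy)-6-[(3-methylbut-2-en-1-yl)oxy]phenyl}butanoic acid
Conditions: H2 (5 bar), [Rh(cod)((S,S)-Et-DuPHOS)]OTf (1 mol %), NaOMe (10 mol %), MeOH, rt
Reagents that add atoms: none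
Why: Rh-catalysed asymmetric hydrogenation of a β-aryl itaconate half-ester, in which the CH2CO2– arm chelates rhodium as an enamide carbonyl does, so the (S,S)-ligand should deliver hydrogen to the face that gives the (R)-succinate (the future C3) while the unchelated trisubstituted prenyl alkene is left alone.

**Step 6**
Reactants: 8 (R)-succinate half-ester
Product: 10 (4R)-4-{2-methoxy-4-(methoxymethoxy)-6-[(3-methylbut-2-en-1-yl)oxy]benzyl}dihydrofuran-2(3H)-one, via hydroxy acid 9 (not isolated)
Conditions: KOH (1.0 equiv), EtOH; CaCl2, NaBH4, –10 °C to rt; cold 1 M HCl to pH 3, EtOAc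
Reagents that add atoms: none
Why: Chemoselective borohydride reduction of the ester beside the inert carboxylate salt, followed by spontaneous γ-lactonisation, which moves the stereocentre out of the enolisable α-position without touching its bonds.

**Step 7**
Reactants: 10 (R)-lactone with O-prenyl ether
Product: 13 (4R)-4-[6-hydroxy-2-methoxy-4-(methoxymethoxy)-3-(3-methylbut-2-en-1-yl)benzyl]dihydrofuran-2(3H)-one, via ortho-dienone 11 (not isolated), via para-dienone 12 (not isolated)
Conditions: PhNEt2, 200 °C (sealed tube, Ar)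
Reagents that add atoms: none
Why: Tandem aromatic Claisen–Cope rearrangement, in which the [3,3] shift to the free ortho carbon gives the crowded 1,1-dimethylallyl dienone 11, which should undergo a second [3,3] shift to the para carbon (between OMe and OMOM) faster than it enolises, so that 12 tautomerises to the phenol with a normal prenyl group at the future C6 and O1 set free.

**Step 8**
Reactants: 13 phenol lactone
Product: 14 (3R)-3-(hydroxymethyl)-4-[6-hydroxy-2-methoxy-4-(methoxymethoxy)-3-(3-methylbut-2-en-1-yl)phenyl]-N-methoxy-N-methylbutanamide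
Conditions: MeNH(OMe)·HCl (4 equiv), i-PrMgCl (9 equiv), THF, –20 to 0 °C; aq NH4Cl
Reagents that add atoms: N,O-dimethylhydroxylamine hydrochloride, CNOC.Cl
Why: Weinreb aminolysis of the lactone with the magnesium amide frees the primary alcohol and turns the carboxyl carbon into a ketone precursor under non-acidic conditions that spare the MOM and prenyl groups.

**Step 9**
Reactants: 14 hydroxy Weinreb amide
Product: 15 2-[(3R)-5-methoxy-7-(methoxymethoxy)-6-(3-methylbut-2-en-1-yl)chroman-3-yl]-N-methoxy-N-methylacetamide
Conditions: PPh3, DIAD, THF (0.02 M), 0 °C to rt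
Reagents that add atoms: none
Why: Intramolecular Mitsunobu etherification closes ring C (6-exo-tet) at the primary carbon, where the phenoxide should outrun the amide oxygen as nucleophile, and C3 takes no part in the substitution.

**Step 10**
Reactants: 15 chroman Weinreb amide; 16 vinylmagnesium bromide
Product: 17 1-[(3R)-5-methoxy-7-(methoxymethoxy)-6-(3-methylbut-2-en-1-yl)chroman-3-yl]but-3-en-2-one
Conditions: THF, –78 to 0 °C; inverse quench into cold 1 M HCl
Reagents that add atoms: none
Why: Weinreb ketone synthesis, in which the magnesium chelate prevents over-addition and the inverse acidic quench protonates the released amine before it can add to the enone.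

**Step 11**
Reactants: 17 vinyl ketone
Product: 19 1-diazo-1-[(3R)-5-methoxy-7-(methoxymethoxy)-6-(3-methylbut-2-en-1-yl)chroman-3-yl]but-3-en-2-one, via trifluoroacetyl diketone 18 (not isolated)
Conditions: 17 added to LiHMDS (1.1 equiv), THF, –78 °C; CF3CO2CH2CF3; then MsN3, Et3N, H2O (1 equiv), MeCN, rt
Reagents that add atoms: methanesulfonyl azide, CS(=O)(=O)N=[N+]=[N-]; 2,2,2-trifluoroethyl trifluoroacetate, O=C(OCC(F)(F)F)C(F)(F)F (its CF3CO group stays only in 18)
Why: Detrifluoroacetylative diazo transfer, in which the only enolisable position (the CH2 next to C3) is acylated at –78 °C and the activated diketone then accepts the diazo group under mild amine base with loss of the trifluoroacetyl group, conditions developed for base-sensitive enones.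

**Step 12**
Reactants: 4 prenyl bromide; 20 ethynylmagnesium bromide
Product: 21 5-methylhex-4-en-1-yne
Conditions: CuCl (5 mol %), THF, 0 to 50 °C; fractional distillation
Reagents that add atoms: none
Why: Copper-catalysed allylic coupling of an alkynyl Grignard reagent, which with prenyl halides should proceed at the primary carbon (SN2) to give the linear skipped enyne.

**Step 13**
Reactants: 21 5-methylhex-4-en-1-yne
Product: 23 triisopropyl[(5-methylhex-4-en-1-yn-1-yl)oxy]silane, via lithium ynolate 22 (not isolated)
Conditions: n-BuLi, THF, –78 °C; t-BuOOLi (t-BuOOH + LiHMDS), –78 to 0 °C; TIPSOTf, –78 °C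
Reagents that add atoms: tert-butyl hydroperoxide, CC(C)(C)OO; triisopropylsilyl triflate, CC(C)[Si](C(C)C)(C(C)C)OS(=O)(=O)C(F)(F)F
Why: Oxidation of the lithium acetylide by lithium tert-butyl peroxide gives the ynolate, which the bulky silyl triflate should trap on oxygen, and the nucleophilic peroxide does not attack the unactivated alkene.

**Step 14**
Reactants: 19 diazo vinyl ketone; 23 prenyl siloxyalkyne
Product: 27 (3R)-4'-hydroxy-5-methoxy-7-(methoxymethoxy)-6,3'-bis(3-methylbut-2-en-1-yl)-2'-(triisopropylsilyloxy)isoflavan, via vinylketene 24 (not isolated), via vinylcyclobutenone 25 (not isolated), via dienylketene 26 (not isolated)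
Conditions: 23 (1.5 equiv), hν (254 nm, Vycor), degassed ClCH2CH2Cl (0.05 M), 25 °C; then 80 °C
Reagents that add atoms: none
Why: Direct irradiation expels N2 and, in the s-Z conformer, the vinyl group shifts from the carbonyl carbon to the diazo carbon (photo-Wolff rearrangement, C1'–C6') to give vinylketene 24, whose ketene carbon is attacked by the nucleophilic prenyl-bearing carbon of the polarised siloxyalkyne in a [2+2] cycloaddition (C3'–C4' and C1'–C2') to give 25. Light or the final heating opens the strained 25 by reversible four-electron electrocyclic cleavage of the old C1'–C4' bond to dienylketene 26, and ring B then closes by six-electron disrotatory electrocyclisation (C4'–C5') followed by tautomerisation of the cyclohexadienone to the phenol. The closest known reaction type is the Danheiser benzannulation in its diazo ketone variant, which with siloxyalkynes gives resorcinol monosilyl ethers. No lasting stereocentre is formed: the quaternary carbon of 25 arises without control and is erased on ring opening, while C3 carries no acidic hydrogen and lies outside every π system of the productive cascade, so its configuration should be retained. Regioselectivity is needed in the [2+2] step and is secured by the silyloxy donor, so that the ketene carbon becomes C4' with a free OH and the ynol carbon becomes C2' with OTIPS. Chemoselectivity is needed for vinyl migration over a 1,2-shift of the C3 hydrogen to the carbene centre, and it rests on singlet excitation, on the high migratory aptitude of the sp2 group and on the small vinyl group, which keeps the s-Z conformer populated.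

**Step 15**
Reactants: 27 benzannulation product
Product: 28 (3R)-5-methoxy-7,4'-bis(methoxymethoxy)-6,3'-bis(3-methylbut-2-en-1-yl)-2'-(triisopropylsilyloxy)isoflavan
Conditions: MOMCl, i-Pr2NEt, CH2Cl2, 0 °C to rt
Reagents that add atoms: chloromethyl methyl ether (MOMCl), COCCl
Why: Williamson-type acetal ether formation on the only free hydroxyl blocks O4', so that it cannot later compete for the 3'-prenyl group.

**Step 16**
Reactants: 28 bis-MOM silyl ether
Product: 29 (3R)-2'-hydroxy-5-methoxy-7,4'-bis(methoxymethoxy)-6,3'-bis(3-methylbut-2-en-1-yl)isoflavan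
Conditions: TBAF (1.1 equiv), THF, 0 °C; aq NH4Cl
Reagents that add atoms: none
Why: Fluoride-induced desilylation of an aryl silyl ether, driven by the Si–F bond and the good phenoxide leaving group, frees O2' alone because MOM ethers are inert to fluoride.

**Step 17**
Reactants: 29 2'-phenol
Product: 30 (3R)-5-methoxy-7-(methoxymethoxy)-3-[5-(methoxymethoxy)-2,2-dimethyl-2H-chromen-8-yl]-6-(3-methylbut-2-en-1-yl)chroman
Conditions: Pd(dba)2 (10 mol %), KHCO3 (1.1 equiv), DMSO–H2O 9:1, air, 60 °C
Reagents that add atoms: none
Why: Aerobic Pd(II) oxidative cyclisation of an o-prenylphenol (Wacker-type), in which the phenoxide bonds to the tertiary terminus of the palladium-activated prenyl unit and loss of a benzylic hydrogen gives the 2,2-dimethylchromene (ring D), while the ring A prenyl group has no neighbouring free hydroxyl.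

**Step 18**
Reactants: 30 bis-MOM chromene
Product: 31 (3R)-3-(5-hydroxy-2,2-dimethyl-2H-chromen-8-yl)-5-methoxy-6-(3-methylbut-2-en-1-yl)chroman-7-ol
Conditions: HCl (ca. 1 M in MeOH), 35–40 °C
Reagents that add atoms: none
Why: Acid-catalysed transacetalisation of both phenolic MOM ethers to methanol, a standard deprotection for prenylated and pyrano-fused phenols when acid strength and temperature are kept low.

**Compound list**

| No. | Name | SMILES | Role |
|---|---|---|---|
| 1 | 2,4,6-trihydroxybenzaldehyde | O=Cc1c(O)cc(O)cc1O | starting material |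
| 2 | 2,6-dihydroxy-4-(methoxymethoxy)benzaldehyde | O=Cc1c(O)cc(OCOC)cc1O | intermediate |
| 3 | 2-hydroxy-6-methoxy-4-(methoxymethoxy)benzaldehyde | COc1cc(OCOC)cc(O)c1C=O | intermediate |
| 4 | prenyl bromide | CC(C)=CCBr | starting material |
| 5 | 2-methoxy-4-(methoxymethoxy)-6-(prenyloxy)benzaldehyde | COc1cc(OCOC)cc(OCC=C(C)C)c1C=O | intermediate |
| 6 | dimethyl succinate | COC(=O)CCC(=O)OC | starting material |
| 7 | (E)-arylidenesuccinic acid 1-methyl ester | COc1cc(OCOC)cc(OCC=C(C)C)c1/C=C(\CC(=O)O)C(=O)OC | intermediate |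
| 8 | (R)-2-(arylmethyl)succinic acid 1-methyl ester | COc1cc(OCOC)cc(OCC=C(C)C)c1C[C@H](CC(=O)O)C(=O)OC | intermediate |
| 9 | (3R)-3-(hydroxymethyl)-4-arylbutanoic acid | COc1cc(OCOC)cc(OCC=C(C)C)c1C[C@H](CC(=O)O)CO | intermediate |
| 10 | (4R)-4-(arylmethyl)butyrolactone, O-prenyl ether | COc1cc(OCOC)cc(OCC=C(C)C)c1C[C@H]1COC(=O)C1 | intermediate |
| 11 | ortho-dienone, 6-(2-methylbut-3-en-2-yl)cyclohexa-2,4-dienone | COC1=C(C[C@H]2COC(=O)C2)C(=O)C(C(C)(C)C=C)C(OCOC)=C1 | intermediate |
| 12 | para-dienone, 4-prenylcyclohexa-2,5-dienone | COC1=C(C[C@H]2COC(=O)C2)C(=O)C=C(OCOC)C1CC=C(C)C | intermediate |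
| 13 | (4R)-4-[6-hydroxy-2-methoxy-4-(methoxymethoxy)-3-prenylbenzyl]butyrolactone | COc1c(CC=C(C)C)c(OCOC)cc(O)c1C[C@H]1COC(=O)C1 | intermediate |
| 14 | (3R)-hydroxy Weinreb amide | COc1c(CC=C(C)C)c(OCOC)cc(O)c1C[C@H](CC(=O)N(C)OC)CO | intermediate |
| 15 | (3R)-chroman-3-ylacetic Weinreb amide | COc1c(CC=C(C)C)c(OCOC)cc2c1C[C@H](CC(=O)N(C)OC)CO2 | intermediate |
| 16 | vinylmagnesium bromide | C=C[Mg]Br | starting material |
| 17 | 1-[(3R)-chroman-3-yl]but-3-en-2-one | COc1c(CC=C(C)C)c(OCOC)cc2c1C[C@H](CC(=O)C=C)CO2 | intermediate |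
| 18 | 3-[(3R)-chroman-3-yl]-1,1,1-trifluorohex-5-ene-2,4-dione | COc1c(CC=C(C)C)c(OCOC)cc2c1C[C@H](C(C(=O)C=C)C(=O)C(F)(F)F)CO2 | intermediate |
| 19 | 1-diazo-1-[(3R)-chroman-3-yl]but-3-en-2-one | COc1c(CC=C(C)C)c(OCOC)cc2c1C[C@H](C(=[N+]=[N-])C(=O)C=C)CO2 | intermediate |
| 20 | ethynylmagnesium bromide | C#C[Mg]Br | starting material |
| 21 | 5-methylhex-4-en-1-yne | C#CCC=C(C)C | intermediate |
| 22 | lithium 5-methylhex-4-en-1-yn-1-olate | CC(C)=CCC#C[O-].[Li+] | intermediate |
| 23 | triisopropyl[(5-methylhex-4-en-1-yn-1-yl)oxy]silane | CC(C)=CCC#CO[Si](C(C)C)(C(C)C)C(C)C | intermediate |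
| 24 | 2-[(3R)-chroman-3-yl]buta-1,3-dien-1-one (vinylketene) | COc1c(CC=C(C)C)c(OCOC)cc2c1C[C@H](C(C=C)=C=O)CO2 | intermediate |
| 25 | 4-[(3R)-chroman-3-yl]-2-prenyl-3-(triisopropylsilyloxy)-4-vinylcyclobut-2-enone | COc1c(CC=C(C)C)c(OCOC)cc2c1C[C@H](C1(C=C)C(=O)C(CC=C(C)C)=C1O[Si](C(C)C)(C(C)C)C(C)C)CO2 | intermediate |
| 26 | dienylketene (vinyl cis to the ketenyl carbon) | COc1c(CC=C(C)C)c(OCOC)cc2c1C[C@H](/C(C=C)=C(\O[Si](C(C)C)(C(C)C)C(C)C)C(CC=C(C)C)=C=O)CO2 | intermediate |
| 27 | (3R)-isoflavan, 4'-OH, 3'-prenyl, 2'-OTIPS, 7-OMOM | COc1c(CC=C(C)C)c(OCOC)cc2c1C[C@H](c1ccc(O)c(CC=C(C)C)c1O[Si](C(C)C)(C(C)C)C(C)C)CO2 | intermediate |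
| 28 | (3R)-isoflavan, 4'-OMOM, 2'-OTIPS, 7-OMOM | COc1c(CC=C(C)C)c(OCOC)cc2c1C[C@H](c1ccc(OCOC)c(CC=C(C)C)c1O[Si](C(C)C)(C(C)C)C(C)C)CO2 | intermediate |
| 29 | (3R)-isoflavan, 2'-OH, 4'-OMOM, 7-OMOM | COc1c(CC=C(C)C)c(OCOC)cc2c1C[C@H](c1ccc(OCOC)c(CC=C(C)C)c1O)CO2 | intermediate |
| 30 | (3R)-bis-MOM pyranoisoflavan | COc1c(CC=C(C)C)c(OCOC)cc2c1C[C@H](c1ccc(OCOC)c3c1OC(C)(C)C=C3)CO2 | intermediate |
| 31 | (3R)-3-(5-hydroxy-2,2-dimethyl-2H-chromen-8-yl)-5-methoxy-6-prenylchroman-7-ol | COc1c(CC=C(C)C)c(O)cc2c1C[C@H](c1ccc(O)c3c1OC(C)(C)C=C3)CO2 | target |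

**Step count**
- Total steps: 18.
- Longest linear sequence: 16 (steps 1–11 and 14–18). Steps 12–13 form the side branch to 23.

**Steps most likely to fail**

1. **Step 14.**
   - *What may go wrong:*
     - After loss of nitrogen, a 1,2-shift of the tertiary C3 hydrogen to the carbene centre may compete with vinyl migration. This would consume the diazo ketone and erase the stereocentre.
     - In the dienylketene isomer with the chromanyl group turned towards the ketene, a 1,5-hydrogen shift may drain material.
     - Light absorption by ring A and by the product may slow the photolysis.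
     - The product phenol may intercept the ketene.
   - *Fallback (the same vinylketene without a carbene), from 15 back to 27:*
     - Hydrolysis of the amide (KOH, aq EtOH, reflux) would give the chroman-3-ylacetic acid F1.
     - Its dianion (LDA, 2.2 equiv, THF) would add to acetaldehyde to give the β-hydroxy acid F2.
     - Acetylation (Ac2O, Et3N, DMAP) and DBU-induced E1cB elimination, with aqueous LiOH work-up, would give the 2-(chroman-3-yl)but-2-enoic acid F3.
     - 1-Chloro-N,N,2-trimethylprop-1-en-1-amine would convert F3 under neutral conditions into the acid chloride F4.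
     - Slow addition of F4 to Et3N and 23 in toluene at 80–110 °C would generate vinylketene 24 by 1,4-dehydrochlorination. Only the methyl hydrogens are vinylogously acidic, so C3 is not touched.
     - Ketene 24 would then run thermally through 25 and 26 to 27.

2. **Step 11.**
   - *What may go wrong:*
     - The unsubstituted enone may suffer conjugate addition of the amide base or of its own enolate (oligomerisation) during enolisation.
     - Once the diazo group is in place, intermolecular dipolar cycloaddition onto the free acryloyl terminus may erode the product on concentration or storage.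
   - *Fallback (traceless silyl cap on the vinyl terminus), from 15 back to 27:*
     - (E)-2-(Trimethylsilyl)vinyllithium, made from (E)-(2-bromovinyl)trimethylsilane and t-BuLi, would give the β-silyl enone F5. It is a much poorer Michael acceptor and dipolarophile.
     - The same two-stage diazo transfer, through the trifluoroacetyl diketone F6, would give the diazo ketone F7.
     - Irradiation of F7 with 23 as in step 14 would run the same cascade.
     - The ring closure places silicon on the sp3 carbon next to the dienone carbonyl, from which a 1,3 carbon-to-oxygen silyl shift should aromatise the ring to the 4'-O-trimethylsilyl ether F8.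
     - Brief treatment with K2CO3 in MeOH at 0 °C would cleave only the TMS ether and give 27.

3. **Step 17.**
   - *What may go wrong:*
     - 5-exo oxypalladation may compete with the 6-endo closure.
     - Allylic C–H palladation of the ring A prenyl group, or slow catalyst reoxidation, may cause loss of material.
   - *Fallback (selenium in place of palladium), from 29 back to 30:*
     - N-(Phenylseleno)phthalimide (1.05 equiv) with catalytic camphorsulfonic acid in CH2Cl2 at –78 to 0 °C would effect Markovnikov 6-endo selenoetherification by O2', giving the 3''-phenylselanyl-2'',2''-dimethylchroman F9.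
     - The ring A prenyl group has no internal nucleophile and its seleniranium ion forms reversibly.
     - Oxidation at selenium (m-CPBA, 1.0 equiv, –78 °C, then i-Pr2NH, rt) and syn-elimination would give 30. The elimination can only take the benzylic C4'' hydrogen, because C2'' is quaternary.

**Further compounds**
F1 | step 14 | 2-[(3R)-5-methoxy-7-(methoxymethoxy)-6-prenylchroman-3-yl]acetic acid | COc1c(CC=C(C)C)c(OCOC)cc2c1C[C@H](CC(=O)O)CO2
F2 | step 14 | 3-hydroxy-2-(chroman-3-yl)butanoic acid (C3 as in 15, mixture at the two new centres) | COc1c(CC=C(C)C)c(OCOC)cc2c1C[C@H](C(C(C)O)C(=O)O)CO2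
F3 | step 14 | 2-(chroman-3-yl)but-2-enoic acid (C3 as in 15, E/Z mixture) | COc1c(CC=C(C)C)c(OCOC)cc2c1C[C@H](C(=CC)C(=O)O)CO2
F4 | step 14 | 2-(chroman-3-yl)but-2-enoyl chloride (C3 as in 15, E/Z mixture) | COc1c(CC=C(C)C)c(OCOC)cc2c1C[C@H](C(=CC)C(=O)Cl)CO2
F5 | step 11 | (E)-1-[(3R)-chroman-3-yl]-4-(trimethylsilyl)but-3-en-2-one | COc1c(CC=C(C)C)c(OCOC)cc2c1C[C@H](CC(=O)/C=C/[Si](C)(C)C)CO2
F6 | step 11 | (E)-3-(chroman-3-yl)-1,1,1-trifluoro-6-(trimethylsilyl)hex-5-ene-2,4-dione (C3 as in 15) | COc1c(CC=C(C)C)c(OCOC)cc2c1C[C@H](C(C(=O)/C=C/[Si](C)(C)C)C(=O)C(F)(F)F)CO2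
F7 | step 11 | (E)-1-diazo-1-[(3R)-chroman-3-yl]-4-(trimethylsilyl)but-3-en-2-one | COc1c(CC=C(C)C)c(OCOC)cc2c1C[C@H](C(=[N+]=[N-])C(=O)/C=C/[Si](C)(C)C)CO2
F8 | step 11 | (3R)-isoflavan, 4'-OTMS, 3'-prenyl, 2'-OTIPS, 7-OMOM | COc1c(CC=C(C)C)c(OCOC)cc2c1C[C@H](c1ccc(O[Si](C)(C)C)c(CC=C(C)C)c1O[Si](C(C)C)(C(C)C)C(C)C)CO2
F9 | step 17 | (3R)-3-[5-(methoxymethoxy)-2,2-dimethyl-3-(phenylselanyl)chroman-8-yl]-5-methoxy-7-(methoxymethoxy)-6-prenylchroman (mixture at the selenium-bearing carbon) | COc1c(CC=C(C)C)c(OCOC)cc2c1C[C@H](c1ccc(OCOC)c3c1OC(C)(C)C([Se]c1ccccc1)C3)CO2
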